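The easy step first: a remainder that decays exponentially can be counted in half-lives, and each one leaves half of what stood before.

- theta: electrophile 20 mM; nucleophile 1.05 equiv; the very flask that is asked about, followed so far
- flask: electrophile 20 mM; nucleophile 1.05 equiv; time 1.0 h

theta run (percent of the electrophile charged)

| time / min | electrophile / % | product / % |
|---|---|---|
| 6.00 | 14.6 | 85.1 |
| 12.0 | 11.3 | 88.3 |
| 20.0 | 6.7 | 93.2 |
| 25.0 | 6.0 | 93.6 |
| 30.0 | 5.2 | 95.3 |

(scatter of a reading: 1 percentage point)

- the earlier runs were read with a standard deviation of 1 percentage point
- the earlier runs do not show how much of nucleophile is bound; that part of a forecast is a guess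

- part of the electrophile that has reacted at 1.0 h
- share of free nucleophile in free nucleophile and protonated nucleophile together, at 1.0 h

In this flask the electrophile stands at 14.6% after 6.00 min, then needs until 30.0 min to reach 5.2%. I choose to treat the tail as pseudo-first-order and read from it the late half-life, the time in which the late remainder of electrophile falls by a factor of 2:

late half-life = (30.0 min − 12.0 min) × ln(2) / ln(11.3% / 5.2%) = 16.1 min

Now I turn the settings by hand. Time comes first: from the last reading to 1.0 h lie 1.87 half-lives, so in this flask

electrophile left = 5.2% / 2^1.87 = 1.43%, reacted 98.6%

The nucleophile comes next: at 1.05 equiv, above one equivalent, its charge leaves room for the whole electrophile. Last is the electrophile charge: if I divide it by some factor at fixed equivalents, I assume that the clock stretches by that factor, as for a single step between two partners. The readings do not show bound nucleophile, so I commit to no free share.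

The forecast, made from the same runs, puts 97.3% reacted, below my figure, and 25% free, of which it says “This is only a guess”.

This flask gives 98.2% reacted and a free share of 95.9%.

    electrophile + nucleophile → acid set free + product (k = 6.20 /M/s)
    nucleophile + acid set free ⇌ protonated nucleophile, settled at all times (K = 670 /M)
    nucleophile ⇌ dormant form (K = 13.0, k = 0.0120 /s)
    acid set free → by-product carried off (k = 0.00360 /s)

The electrophile of this flask goes from 4.91% at 0.500 h to 1.81% at 1.00 h, which is 20.9 min per halving over that stretch. The neighbouring flask charges 5.0 mM of electrophile at the same equivalents. Stretching the clock, its 1.0 h corresponds to 15.0 min on the curve of the 20 mM flask, 3.00 min past the reading at 12.0 min, so with the late half-life of 16.1 min I count 9.93% left. That neighbouring flask holds 10% of its electrophile at 1.00 h.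

The numbers in the tables were computed with made-up constants.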